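If two flasks are compared at equal product rather than at equal time, the clock drops out of the comparison, and what remains is one rate divided by another.

| setting | south-west | south | north-west |
|---|---|---|---|
| starting material | 80.0 mM | 80.0 mM | 80.0 mM |
| free catalyst | 0.800 mM | 0.400 mM | 0.800 mM |
| time |  |  | 900 min |

| south-west run: time / min | south-west run: [product] / mM | south run: time / min | south run: [product] / mM |
|---|---|---|---|
| 6.0 | 1.91 | 6.0 | 0.46 |
| 11 | 3.67 | 11 | 1.36 |
| 22 | 7.58 | 22 | 1.82 |
| 41 | 14.15 | 41 | 3.00 |
| 79 | 28.13 | 79 | 6.06 |
| 150 | 54.72 | 150 | 10.27 |

(each reading ± 0.2 mM)

- how the opening rate goes with [free catalyst] round the charge of the south-west run: the exponent of the rate at two percent of starting material gone to product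
- product in the north-west run at 900 min, as a share of the starting material charged

- Overall: starting material -> product, with free catalyst as catalyst.
- Constant volume, constant temperature.
- Readings of a species count what is bound in complexes too.
- An order is taken over about fifteen percent of the charge, up and down.

My reckoning starts with the openings. The south-west run makes its first few mM at 0.354 mM min⁻¹, and the south run crosses nearly the same span of product at 0.0767 mM min⁻¹. Their quotient, 4.62, is the same-product rate ratio. Its logarithm over that of the catalyst ratio gives an apparent order of 2.21, a reading that carries the scatter and spans the whole step between the charges.

Next comes the slowing. Between the last two readings, the south-west run runs at 0.375 mM min⁻¹, a factor of 1.06 on its opening, so these readings show no slowing. The south run falls to 0.0593 mM min⁻¹, a factor of 0.773. The north-west run has the south-west charge. The south run's decline, as read, takes about 280 min per factor of e. As a rough estimate, a rate of the south-west size decaying that way from 150 min onward sums to 105 mM, more than the 25.3 mM of product that the south-west run still lacks of its charge at that time. I therefore expect product in the north-west run to stand close to the charge at 900 min.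

The forecast gives 1.9 for the exponent, lower than my reading, and 98% for the north-west run: “essentially complete, barring an unseen equilibrium or late catalyst death”.

    free catalyst + starting material ⇌ catalyst-substrate complex, settled at all times (93.00 M⁻¹)
    catalyst-substrate complex + free catalyst → product + 2 free catalyst (8160 M⁻¹ min⁻¹)
    free catalyst → spent catalyst (0.02046 min⁻¹)
    catalyst-substrate complex + starting material ⇌ doubly bound catalyst, settled at all times (4.040 M⁻¹)

The flask gives an exponent of 2.1 and 96.8% of the charge as product in the north-west run at 900 min. Product in the south-west run came to half of the starting material charged at 111 min, earlier than the time asked of the north-west run. Multiplied by the ratio 4.62, the 57.3 min that the south-west run needed for product to reach a quarter of the charge gives 265 min for the south run, and the south run took longer than that, 498 min.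

The numbers in the tables were generated by integration from invented constants; noise was put on by code.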